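- Starting complex trades a leaving ligand for an incoming ligand one for one, so dilution by the feed cancels in the ratio of the two free ligands, and the question is what end state, a position of equilibrium, that ratio reaches.

common to all: starting complex 0.0050 M (fed, over 10 s)

|  | incoming ligand | leaving ligand | remark | time |
|---|---|---|---|---|
| east | 10 mM | 2.5 mM | run made earlier; the fed solution adds 0.50 times the starting volume |  |
| south-east | 10 mM | 3.8 mM | run made earlier; the fed solution adds 0.50 times the starting volume |  |
| south | 15 mM | 5 mM | run made earlier; the fed solution adds 0.50 times the starting volume |  |
| flask | 10.0 mM | 5.00 mM | the fed solution adds 0.50 times the starting volume | 5.0 min |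

- east (time / min: starting complex / %, complex with three exchanged / %): 0.250: 53.2, 1.8; 0.333: 48.5, 2.9; 0.500: 44.2, 4.1; 0.833: 42.8, 5.8; 1.33: 42.6, 6.1; 2.00: 43.8, 5.8; 3.00: 43.2, 5.8
- south-east (time / min: starting complex / %, complex with three exchanged / %): 0.250: 55.7, 1.7; 0.333: 49.9, 1.4; 0.500: 47.4, 3.0; 0.833: 45.4, 5.3; 1.33: 46.7, 4.2; 2.00: 45.5, 4.6; 3.00: 46.3, 4.3
- south (time / min: starting complex / %, complex with three exchanged / %): 0.250: 47.9, 3.6; 0.417: 41.3, 5.9; 0.833: 40.3, 6.9; 1.50: 39.8, 6.8; 3.00: 39.9, 6.6

(scatter of a reading: 0.5 percentage points)

1. at 5.0 min, what has stopped the reaction, if anything has (forward and back rates have come level / it is still moving / the incoming ligand has run out first / all of the starting complex has reacted)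
2. conversion of starting complex at 5.0 min
3. amount of complex with three exchanged at 5.0 min, in percent of the starting complex charged
4. amount of complex with one exchanged at 5.0 min, in percent of the starting complex charged
5. amount of complex with three exchanged if the flask were left three thousand times as long, in percent of the starting complex charged

- charges are per starting volume, the dose included; the dosed solution carries all of it
- the analysis behind the earlier runs scatters by 0.5 percentage points, standard deviation
- what has gone from starting complex into another species counts as reacted, even if it can come back
- the reaction counts as stopped when no species that holds the starting complex changes by six tenths of a point or more over the second half of the time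

- The bench rule sets the free ligands equal to their charges and, with a balance of one, takes the reacted fraction as incoming over incoming plus leaving, which is 66.7% for this flask.
- On the south run the same rule gives 75.0%, but the last reading shows 60.1% reacted, less than the rule gives.
- The border of the rule is the charge of complex over the charge of leaving ligand: the rule needs this ratio far below one, and in this flask it is 1.00, so the exchange itself shifts the free ligands.
- My own reckoning counts one ligand swapped per starting complex lost and forms a balance quotient: reacted over unreacted, divided by free incoming over free leaving.
- The last readings give 0.981 for the east run, 1.03 for the south-east run and 1.01 for the south run.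
- With the quotient set to one, the squared terms cancel and the reacted fraction equals the incoming share, the charge of incoming ligand over the sum of the incoming, leaving and complex charges, which is 50.0% for this flask.
- East-run starting complex reads 42.8% at 0.833 min and 43.2% at 3.00 min, a shift of 0.4 percentage points against a scatter of 0.5 points, and this flask runs longer than that, so the end state should stand by 5.0 min.
- The forecast says forward and back rates have come level, with conversion 51.5% (49.5% to 53.5%), complex with three exchanged 3.5% (2.8% to 4.2%), complex with one exchanged 36% (29% to 42%) and, for the long wait of the last question, complex with three exchanged 3.5% (2.7% to 4.3%). Its caution reads: “Ma is the least certain because it was never measured.” Its conversion stands 1.5 points above the incoming share.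
- In the flask forward and back rates have come level, with conversion 52.0%, complex with three exchanged 3.49%, complex with one exchanged 26.6% and, for the long wait of the last question, 0% of complex with three exchanged. Complex with one exchanged lies 9.4 points below the forecast, and the flask holds 15.4% as dormant form at 5.00 min. The incoming share of 50.0% lies 2 points under the conversion.

    starting complex + incoming ligand ⇌ leaving ligand + complex with one exchanged (K = 0.560, k = 11.6 /M/s)
    complex with one exchanged + incoming ligand ⇌ leaving ligand + complex with two exchanged (K = 0.250, k = 29.9 /M/s)
    complex with two exchanged + incoming ligand ⇌ leaving ligand + complex with three exchanged (K = 0.539, k = 6.60 /M/s)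
    starting complex ⇌ dormant form (K = 0.320, k = 0.0204 /s)
    incoming ligand → decomposition product (k = 3.62 × 10⁻⁵ /s)

- For the neighbouring flask with 0.040 M of incoming ligand, the incoming share gives 80.0%. The computed conversion of that flask is 80.5%.

(Readings and results are calculated for an exercise, noise included.)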